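## Retrosynthetic overview

1. Target acid ⇒ aryl lactone on the 5-oxygen (opened last with LiOH); prenyl ⇒ Friedel–Crafts alkylation of the single free aryl C–H.
2. Chromanone ⇒ alkaloid-catalysed oxa-Michael closure of an ortho-tigloyl phenol (sets C2; C3 equilibrated to trans); tigloyl ⇒ Friedel–Crafts acylation with in-situ ortho-demethylation.
3. Key disconnection: phloroglucinol-type lactone ⇒ 3-propylindan-1-one by Baeyer–Villiger ring expansion; the aryl 1,2-shift to oxygen places the third ring oxygen meta to the two resorcinol oxygens.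
4. Indanone ⇒ (R)-3-(2,4-dimethoxyphenyl)hexanoic acid ⇒ resorcinol + (E)-hex-2-enal by a new carbene-catalysed oxidative annulation that sets the benzylic centre.
5. Ring order: resorcinol lactone (made, then opened) → indanone → ring-expanded lactone → chromanone.

Assumption: the SMILES is read as the free acid with 3R in the side chain and 2S,3S (trans) in the chromanone; the facial sense of the two catalyst-controlled steps (1 and 6) is assigned by analogy, and the antipodal or pseudo-enantiomeric catalyst is used if a first run shows the opposite sense.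

## Route

Step 1
Reactants: 1 resorcinol; 2 (E)-hex-2-enal
Product: 3 (4R)-7-hydroxy-4-propyl-3,4-dihydro-2H-chromen-2-one
Conditions: 1 (3 equiv), (5aS,10bR)-2-mesityl-5a,10b-dihydro-4H,6H-indeno[2,1-b][1,2,4]triazolo[4,3-d][1,4]oxazin-2-ium chloride (10 mol %), DBU (20 mol %), 3,3',5,5'-tetra-tert-butyldiphenoquinone (1.1 equiv), 4 Å MS, PhMe/THF, rt, slow addition of 2
Reagents that add atoms: none
Why: Proposed new method: the carbene adds to enal 2 and the Breslow intermediate is oxidised by the bisquinone to an α,β-unsaturated acyl azolium, whose β-carbon is attacked by C4 of resorcinol monoanion (para to one oxygen, ortho to the other, directly or by O-addition and [3,3] shift) on the face left open by the aminoindanol backbone, after which the ortho OH acylates and releases the carbene, so the benzylic R centre is set under catalyst control; the closest known reaction type is the carbene-catalysed oxidative formal [3+3] annulation of enals with naphthols and 1,3-dicarbonyl compounds, not yet shown for plain resorcinol with a β-alkyl enal.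

Step 2
Reactants: 3 (4R)-7-hydroxy-4-propyl-3,4-dihydro-2H-chromen-2-one
Product: 5 (3R)-3-(2,4-dimethoxyphenyl)hexanoic acid, via ring-opened dihydroxy acid 4 (not isolated)
Conditions: NaOH (6 equiv), Me2SO4 (3.5 equiv), H2O/THF, 0 → 60 °C; then HCl to pH 2
Reagents that add atoms: dimethyl sulfate COS(=O)(=O)OC; sodium hydroxide [Na+].[OH-]
Why: Hydroxide opens the aryl lactone (saponification) and both phenoxides are O-methylated (Williamson-type etherification), any methyl ester being re-saponified, so the oxygen that was tied up in the lactone becomes the future 7-OMe while the stereocentre is untouched.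

Step 3
Reactants: 5 (3R)-3-(2,4-dimethoxyphenyl)hexanoic acid
Product: 6 (3R)-4,6-dimethoxy-3-propyl-2,3-dihydro-1H-inden-1-one
Conditions: P2O5/MeSO3H (1:10 w/w, Eaton's reagent), 0.05 M, slow addition, 50 °C
Reagents that add atoms: none
Why: Intramolecular Friedel–Crafts acylation, in which the tethered acylium can reach only the one free ortho position (meta to both methoxy groups) and five-membered ring closure at high dilution outruns intermolecular acylation; the benzylic centre has no acidic hydrogen and is retained.

Step 4
Reactants: 6 (3R)-4,6-dimethoxy-3-propyl-2,3-dihydro-1H-inden-1-one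
Product: 7 (4R)-5,7-dimethoxy-4-propyl-3,4-dihydro-2H-chromen-2-one
Conditions: mCPBA (1.5 equiv), CF3CO2H (1 equiv), CH2Cl2, 0 °C → rt, dark
Reagents that add atoms: 3-chloroperoxybenzoic acid OOC(=O)c1cccc(Cl)c1
Why: Baeyer–Villiger oxidation, in which the aryl group of the Criegee adduct migrates in preference to the primary CH2 (1,2-shift from carbon to oxygen), expanding the five-membered ketone to the six-membered aryl lactone and installing the third ring oxygen; the stereocentre is remote from the migrating bond and is retained.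

Step 5
Reactants: 7 (4R)-5,7-dimethoxy-4-propyl-3,4-dihydro-2H-chromen-2-one; 8 (E)-2-methylbut-2-enoyl chloride (tigloyl chloride)
Product: 10 (4R)-7-hydroxy-5-methoxy-8-[(E)-2-methylbut-2-enoyl]-4-propyl-3,4-dihydro-2H-chromen-2-one, via dimethoxy tigloyl ketone 9 (not isolated)
Conditions: AlCl3 (3.5 equiv), CH2Cl2, 0 °C → rt; cold 1 M HCl work-up
Reagents that add atoms: none
Why: Friedel–Crafts acylation goes to C8 (para to 5-OMe, ortho to 7-OMe, and flanked by the ring-tied lactone oxygen rather than by two methoxy groups), and AlCl3 chelated to the new ketone then cleaves only the ortho C7 methyl ether, leaving the para 5-OMe; no stereocentre is formed.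

Step 6
Reactants: 10 (4R)-7-hydroxy-5-methoxy-8-[(E)-2-methylbut-2-enoyl]-4-propyl-3,4-dihydro-2H-chromen-2-one
Product: 12 (4R,8S,9S)-5-methoxy-8,9-dimethyl-4-propyl-3,4,8,9-tetrahydro-2H,10H-pyrano[2,3-f]chromene-2,10-dione, via cis chromanone 11 (not isolated)
Conditions: quinidine (20 mol %), PhCl, 15 °C; then MgI2 (1.5 equiv), PhMe/Et2O, rt
Reagents that add atoms: none
Why: Cinchona-alkaloid-catalysed intramolecular oxa-Michael addition, in which the quinuclidine nitrogen deprotonates the phenol and the alkaloid hydroxyl binds the enone so that the phenoxide adds to one face of the β-carbon and sets 8S (the pseudo-enantiomeric quinine is known to give the 8R series with ortho-tigloyl phenols of this type), after which MgI2-mediated enolisation equilibrates the α-centre to the more stable trans 9S isomer.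

Step 7
Reactants: 12 (4R,8S,9S)-5-methoxy-8,9-dimethyl-4-propyl-3,4,8,9-tetrahydro-2H,10H-pyrano[2,3-f]chromene-2,10-dione; 13 2-methylbut-3-en-2-ol
Product: 14 (4R,8S,9S)-5-methoxy-8,9-dimethyl-6-(3-methylbut-2-en-1-yl)-4-propyl-3,4,8,9-tetrahydro-2H,10H-pyrano[2,3-f]chromene-2,10-dione
Conditions: 13 (3 equiv, portionwise), BF3·OEt2 (0.5 equiv), dioxane, rt
Reagents that add atoms: none
Why: Friedel–Crafts alkylation, in which BF3 ionises the tertiary allylic alcohol to the prenyl cation and C6, the only free aromatic position (two ortho oxygens, one para oxygen), attacks its unhindered primary terminus; there is no free ortho phenol to close a chroman and the stereocentres are not involved.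

Step 8
Reactants: 14 (4R,8S,9S)-5-methoxy-8,9-dimethyl-6-(3-methylbut-2-en-1-yl)-4-propyl-3,4,8,9-tetrahydro-2H,10H-pyrano[2,3-f]chromene-2,10-dione
Product: 15 (3R)-3-[(2S,3S)-5-hydroxy-7-methoxy-2,3-dimethyl-8-(3-methylbut-2-en-1-yl)-4-oxo-3,4-dihydro-2H-chromen-6-yl]hexanoic acid
Conditions: LiOH·H2O (3 equiv), THF/H2O (3:1), 0 °C, 1 h; then 1 M HCl to pH 3 at 0 °C
Reagents that add atoms: lithium hydroxide [Li+].[OH-]
Why: Saponification of the aryl ester (lactone) at 0 °C is much faster than enolisation or retro-oxa-Michael opening of the chromanone, and the liberated 5-OH is hydrogen-bonded to the C4 ketone so the hydroxy acid survives cold, mild acidification without relactonising; all three stereocentres are retained.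

## Compound list

1 | resorcinol (benzene-1,3-diol) | Oc1cccc(O)c1 | starting material
2 | (E)-hex-2-enal | CCC/C=C/C=O | starting material
3 | (4R)-7-hydroxy-4-propyl-3,4-dihydro-2H-chromen-2-one | CCC[C@@H]1CC(=O)Oc2cc(O)ccc21 | intermediate
4 | (3R)-3-(2,4-dihydroxyphenyl)hexanoic acid (present as its sodium salt) | CCC[C@H](CC(=O)O)c1ccc(O)cc1O | intermediate
5 | (3R)-3-(2,4-dimethoxyphenyl)hexanoic acid | CCC[C@H](CC(=O)O)c1ccc(OC)cc1OC | intermediate
6 | (3R)-4,6-dimethoxy-3-propyl-2,3-dihydro-1H-inden-1-one | CCC[C@@H]1CC(=O)c2cc(OC)cc(OC)c21 | intermediate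
7 | (4R)-5,7-dimethoxy-4-propyl-3,4-dihydro-2H-chromen-2-one | CCC[C@@H]1CC(=O)Oc2cc(OC)cc(OC)c21 | intermediate
8 | (E)-2-methylbut-2-enoyl chloride (tigloyl chloride) | C/C=C(\C)C(=O)Cl | starting material
9 | (4R)-5,7-dimethoxy-8-[(E)-2-methylbut-2-enoyl]-4-propyl-3,4-dihydro-2H-chromen-2-one | CCC[C@@H]1CC(=O)Oc2c(C(=O)/C(C)=C/C)c(OC)cc(OC)c21 | intermediate
10 | (4R)-7-hydroxy-5-methoxy-8-[(E)-2-methylbut-2-enoyl]-4-propyl-3,4-dihydro-2H-chromen-2-one | CCC[C@@H]1CC(=O)Oc2c(C(=O)/C(C)=C/C)c(O)cc(OC)c21 | intermediate
11 | (4R,8S,9R)-5-methoxy-8,9-dimethyl-4-propyl-3,4,8,9-tetrahydro-2H,10H-pyrano[2,3-f]chromene-2,10-dione (cis-dimethyl chromanone fused to the lactone) | CCC[C@@H]1CC(=O)Oc2c1c(OC)cc1O[C@@H](C)[C@@H](C)C(=O)c12 | intermediate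
12 | (4R,8S,9S)-5-methoxy-8,9-dimethyl-4-propyl-3,4,8,9-tetrahydro-2H,10H-pyrano[2,3-f]chromene-2,10-dione (trans-dimethyl chromanone fused to the lactone) | CCC[C@@H]1CC(=O)Oc2c1c(OC)cc1O[C@@H](C)[C@H](C)C(=O)c12 | intermediate
13 | 2-methylbut-3-en-2-ol | CC(C)(O)C=C | starting material
14 | (4R,8S,9S)-5-methoxy-8,9-dimethyl-6-(3-methylbut-2-en-1-yl)-4-propyl-3,4,8,9-tetrahydro-2H,10H-pyrano[2,3-f]chromene-2,10-dione | CCC[C@@H]1CC(=O)Oc2c1c(OC)c(CC=C(C)C)c1O[C@@H](C)[C@H](C)C(=O)c12 | intermediate
15 | (3R)-3-[(2S,3S)-5-hydroxy-7-methoxy-2,3-dimethyl-8-(3-methylbut-2-en-1-yl)-4-oxo-3,4-dihydro-2H-chromen-6-yl]hexanoic acid | CCC[C@H](CC(=O)O)c1c(O)c2c(c(CC=C(C)C)c1OC)O[C@@H](C)[C@H](C)C2=O | target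

## Step count and risks

Total step count: 8. Longest linear sequence: 8 (1 → 15).

Three steps most likely to fail:

**Step 1 (proposed new annulation).** Resorcinol may be too weak a carbon nucleophile, may only be O-acylated, or the β-alkyl acyl azolium may give low ee. The fallback uses known chemistry and sets out from 1. Pd(OAc)2-catalysed hydroarylation–lactonisation with purchased hex-2-ynoic acid (CCCC#CC(=O)O, eight non-hydrogen atoms) in CF3CO2H gives 7-hydroxy-4-propyl-2H-chromen-2-one F1. Copper hydride asymmetric conjugate reduction (Cu(OAc)2·H2O, the antipode of DTBM-SEGPHOS that gives 4R, (EtO)2MeSiH, t-BuOH, THF; fluoride work-up to free the phenol) then comes back to the route at 3.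

**Step 3 (acylation meta to both methoxy groups).** Intermolecular acylation at the activated positions of a second molecule may win over ring closure. The fallback sets out from 3 and inverts the order of C-acylation and O-methylation. Lactone 3 is rearranged in an AlCl3–NaCl melt (170–180 °C), the classical Fries-type conversion of dihydrocoumarins into 4-hydroxyindan-1-ones, where the aluminium phenoxides damp the ring and leave the tethered acylium as the only effective electrophile. This gives (3R)-4,6-dihydroxy-3-propyl-2,3-dihydro-1H-inden-1-one F2; its ee must be checked because the benzylic C–H is exposed to hot Lewis acid. Bis-O-methylation (Me2SO4, K2CO3, acetone, reflux) comes back at 6.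

**Step 7 (Friedel–Crafts prenylation).** Conversion may be low because the ring is only moderately activated, and the new alkene may react further under acid. The fallback sets out from 12. NBS (MeCN, 0 °C) brominates the same single free position to give (4R,8S,9S)-6-bromo-5-methoxy-8,9-dimethyl-4-propyl-3,4,8,9-tetrahydro-2H,10H-pyrano[2,3-f]chromene-2,10-dione F3. A base-free Stille coupling with tributyl(3-methylbut-2-en-1-yl)stannane (CC(C)=CC[Sn](CCCC)(CCCC)CCCC; Pd(PPh3)4, DMF, 90 °C) then comes back at 14 without exposing the chromanone centres to base.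

Further compounds
F1 | step 1 | 7-hydroxy-4-propyl-2H-chromen-2-one | CCCC1=CC(=O)Oc2cc(O)ccc12
F2 | step 3 | (3R)-4,6-dihydroxy-3-propyl-2,3-dihydro-1H-inden-1-one | CCC[C@@H]1CC(=O)c2cc(O)cc(O)c21
F3 | step 7 | (4R,8S,9S)-6-bromo-5-methoxy-8,9-dimethyl-4-propyl-3,4,8,9-tetrahydro-2H,10H-pyrano[2,3-f]chromene-2,10-dione | CCC[C@@H]1CC(=O)Oc2c1c(OC)c(Br)c1O[C@@H](C)[C@H](C)C(=O)c12
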